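**Assumption (one line):** the target is taken as the free hydrogen sulfate exactly as drawn (released in the last acidic work-up); the sense of the chiral amide base (step 2) and of the lipase (step 8) is assumed as stated, and the mirror-image base or the opposite resolution mode is used if either is found reversed.

## Retrosynthetic overview

1. Target ⇐ O-sulfation, then oxidative demethylation/reduction of a 2,5-dimethoxyaryl secondary alcohol.
2. C18–C19 and the E-C17=C18 olefin (with the C17 methyl) ⇐ methylalumination of a terminal alkyne and Pd-catalysed coupling with 2,5-dimethoxybenzyl chloride.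
3. C11–C12 and the 12S carbinol ⇐ sparteine-controlled lithiation–borylation between a C12 carbamate and an ent-drimenyl boronic ester.
4. C12–C17 with the 13S methyl ⇐ 2,6-dimethylphenol: hydrogenation to meso cis-2,6-dimethylcyclohexanone, enantioselective deprotonation (key desymmetrisation), ozonolytic ring opening.
5. Decalin ⇐ (2E,6E)-farnesol: ring A then ring B close in one cation–olefin cascade; the (5R,9R,10R) enantiomer is secured by lipase resolution.

## Route

Step 1
Reactants: 1 2,6-dimethylphenol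
Product: 2 cis-2,6-dimethylcyclohexanone [(2R,6S), meso]
Conditions: H2 (1 MPa), Pd/C, AlCl3 (cat.), CH2Cl2, 50 °C; NaOMe (cat.), MeOH, 25 °C; fractional distillation
Reagents that add atoms: none
Why: Heterogeneous arene hydrogenation stops at the ketone under Pd/Lewis-acid conditions, and base equilibration favours the diequatorial cis (meso) isomer, which is distilled free of trans.

Step 2
Reactants: 2 cis-2,6-dimethylcyclohexanone
Product: 3 {[(6S)-2,6-dimethylcyclohex-1-en-1-yl]oxy}trimethylsilane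
Conditions: (S,S)-bis(1-phenylethyl)amine (2 equiv), n-Bu2Mg (1 equiv), THF, reflux; then Me3SiCl, DMPU, −78 °C, slow addition of 2
Reagents that add atoms: chlorotrimethylsilane, C[Si](C)(C)Cl
Why: Enantioselective deprotonation (Simpkins–Koga-type desymmetrisation with a homochiral magnesium amide and in situ silyl trapping) removes one of the two enantiotopic α-hydrogens, so the untouched α-carbon becomes the 13S methyl stereocentre.

Step 3
Reactants: 3 silyl enol ether
Product: 6 (2S)-2-methyl-6-oxoheptanoic acid, via ozonide 4 (not isolated), via silyl ester 5 (not isolated)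
Conditions: O3, CH2Cl2, −78 °C; Me2S, −78 → 25 °C; H2O
Reagents that add atoms: ozone, [O-][O+]=O
Why: Ozonolysis of the electron-rich tetrasubstituted enol ether cleaves the ring at C12=C17, giving the C12 acid and the C17 methyl ketone under neutral conditions that leave the α-stereocentre intact.

Step 4
Reactants: 6 (2S)-2-methyl-6-oxoheptanoic acid
Product: 7 (6S)-7-hydroxy-6-methylheptan-2-one
Conditions: BH3·SMe2 (1.0 equiv), THF, −10 → 0 °C; MeOH quench
Reagents that add atoms: none
Why: Chemoselective borane reduction, because carboxylic acids (via acyloxyboranes) are reduced markedly faster than dialkyl ketones at or below 0 °C.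

Step 5
Reactants: 7 (6S)-7-hydroxy-6-methylheptan-2-one
Product: 8 (2S)-2-methyl-6-oxoheptyl N,N-diisopropylcarbamate
Conditions: iPr2NCOCl, Et3N, CH2Cl2, reflux
Reagents that add atoms: N,N-diisopropylcarbamoyl chloride, CC(C)N(C(C)C)C(=O)Cl
Why: O-carbamoylation of the primary alcohol installs the Hoppe directing and leaving group needed for the later 1,2-metallate shift.

Step 6
Reactants: 8 keto carbamate
Product: 11 (2S)-2-methyl-7-(trimethylsilyl)hept-6-yn-1-yl N,N-diisopropylcarbamate, via enol phosphate 9 (not isolated), via lithium acetylide 10 (not isolated)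
Conditions: LDA (1.1 equiv), THF, −78 °C; ClP(O)(OEt)2, −78 → 0 °C; LDA (2.5 equiv), −78 → 0 °C; Me3SiCl, −78 → 25 °C
Reagents that add atoms: chlorotrimethylsilane, C[Si](C)(C)Cl
Why: Negishi methyl ketone-to-alkyne conversion (kinetic enol phosphate, then elimination) with in situ C-silylation; the former ketone methyl becomes C18 and the non-acidic C13 centre is untouched.

Step 7
Reactants: 12 (2E,6E)-farnesol
Product: 13 (±)-drimenol
Conditions: FSO3H (8 equiv), 2-nitropropane, −78 °C, 20 min; Et3N quench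
Reagents that add atoms: none
Why: Proton-initiated cation–olefin bicyclisation (Stork–Eschenmoser chair–chair fold) closes ring A then ring B, fixing the trans ring fusion and the equatorial C9 substituent, and kinetic loss of H7 gives the C7=C8 olefin; the product is racemic.

Step 8
Reactants: 13 (±)-drimenol
Product: 14 ent-drimenol [(1R,4aR,8aR)-2,5,5,8a-tetramethyl-1,4,4a,5,6,7,8,8a-octahydronaphthalen-1-yl]methanol
Conditions: Burkholderia cepacia lipase, vinyl acetate, t-BuOMe, 30 °C, to about 55–60% conversion; chromatography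
Reagents that add atoms: none
Why: Lipase-catalysed kinetic resolution (enantioselective transesterification) acylates the (1S,4aS,8aS) alcohol and leaves the required (5R,9R,10R) alcohol in high ee.

Step 9
Reactants: 14 ent-drimenol
Product: 15 ent-drimenyl iodide [(1R,4aR,8aR)-1-(iodomethyl)-2,5,5,8a-tetramethyl-1,4,4a,5,6,7,8,8a-octahydronaphthalene]
Conditions: I2, PPh3, imidazole, CH2Cl2, 0 → 25 °C
Reagents that add atoms: iodine, II
Why: Appel-type iodination of the primary alcohol by displacement of the alkoxyphosphonium at C11, which touches no stereocentre.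

Step 10
Reactants: 15 ent-drimenyl iodide
Product: 16 ent-drimenyl pinacol boronate [4,4,5,5-tetramethyl-2-(ent-drim-7-en-11-yl)-1,3,2-dioxaborolane]
Conditions: B2pin2, CuI (10 mol %), PPh3 (13 mol %), LiOMe, DMF, 25 °C
Reagents that add atoms: bis(pinacolato)diboron, CC1(C)OB(OC1(C)C)B1OC(C)(C)C(C)(C)O1
Why: Copper-catalysed borylation of a primary alkyl iodide, tolerant of the trisubstituted olefin.

Step 11
Reactants: 11 silyl alkyne carbamate; 16 ent-drimenyl pinacol boronate
Product: 21 (2S,3S)-3-methyl-1-[(1R,4aR,8aR)-2,5,5,8a-tetramethyl-1,4,4a,5,6,7,8,8a-octahydronaphthalen-1-yl]oct-7-yn-2-ol, via lithiated carbamate 17 (not isolated), via boronate complex 18 (not isolated), via boronic ester 19 (not isolated), via silyl alkynol 20 (not isolated)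
Conditions: s-BuLi, (−)-sparteine, Et2O, −78 °C, 5 h; 16, −78 °C, 1 h; MgBr2·OEt2, reflux, 12 h; H2O2, NaOH, THF, 0 → 25 °C; K2CO3, MeOH, 25 °C
Reagents that add atoms: hydrogen peroxide, OO
Why: Hoppe–Aggarwal lithiation–borylation, in which sparteine-directed removal of the pro-S hydrogen, retentive borylation, invertive 1,2-metallate shift of C11 and retentive C–B oxidation set 12S under reagent control, syn to the 13S methyl.

Step 12
Reactants: 21 alkynol; 22 2,5-dimethoxybenzyl chloride
Product: 24 (2S,3S,7E)-9-(2,5-dimethoxyphenyl)-3,7-dimethyl-1-[(1R,4aR,8aR)-2,5,5,8a-tetramethyl-1,4,4a,5,6,7,8,8a-octahydronaphthalen-1-yl]non-7-en-2-ol, via alkenylalane 23 (not isolated)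
Conditions: Me3Al (4 equiv), Cp2ZrCl2 (0.25 equiv), CH2Cl2, 0 → 25 °C; evaporate excess Me3Al; 22, Pd(PPh3)4 (5 mol %), THF, 25 °C; dilute HCl work-up
Reagents that add atoms: trimethylaluminium, C[Al](C)C
Why: Negishi zirconocene-catalysed syn-methylalumination places the methyl on C17 and aluminium on C18, and Pd-catalysed alkenyl–benzyl cross-coupling with retention gives the E-trisubstituted olefin.

Step 13
Reactants: 24 dimethoxyaryl alcohol
Product: 25 pyridinium (2S,3S,7E)-9-(2,5-dimethoxyphenyl)-3,7-dimethyl-1-[(1R,4aR,8aR)-2,5,5,8a-tetramethyl-1,4,4a,5,6,7,8,8a-octahydronaphthalen-1-yl]non-7-en-2-yl sulfate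
Conditions: SO3·pyridine (5 equiv), pyridine, 50 °C
Reagents that add atoms: sulfur trioxide–pyridine complex, O=S(=O)([O-])[n+]1ccccc1
Why: O-sulfation at oxygen retains the C12 configuration, and with both phenols still masked as methyl ethers the secondary alcohol is the only site.

Step 14
Reactants: 25 pyridinium sulfate
Product: 27 target hydrogen sulfate (CNP0358517.7), via quinone sulfate 26 (not isolated)
Conditions: (NH4)2Ce(NO3)6 (2.5 equiv), MeCN/H2O, 0 °C, 20 min; Na2S2O4 (aq), 25 °C; HCl to pH 2 at 0 °C, n-BuOH extraction, reversed-phase chromatography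
Reagents that add atoms: water, O
Why: Oxidative demethylation of the 1,4-dimethoxyarene to the quinone, followed by dithionite reduction to the hydroquinone, under brief cold conditions that spare the alkyl sulfate and both olefins.

## Compound list

1 | 2,6-dimethylphenol | Cc1cccc(C)c1O | starting material
2 | cis-2,6-dimethylcyclohexanone, (2R,6S), meso | C[C@H]1CCC[C@@H](C)C1=O | intermediate
3 | {[(6S)-2,6-dimethylcyclohex-1-en-1-yl]oxy}trimethylsilane | C[C@H]1CCCC(C)=C1O[Si](C)(C)C | intermediate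
4 | ozonide of 3, (5S)-1,5-dimethyl-6-(trimethylsilyloxy)-7,8,9-trioxabicyclo[4.2.1]nonane | C[C@H]1CCCC2(C)OOC1(O[Si](C)(C)C)O2 | intermediate (not isolated)
5 | trimethylsilyl (2S)-2-methyl-6-oxoheptanoate | C[C@@H](CCCC(C)=O)C(=O)O[Si](C)(C)C | intermediate (not isolated)
6 | (2S)-2-methyl-6-oxoheptanoic acid | C[C@@H](CCCC(C)=O)C(=O)O | intermediate
7 | (6S)-7-hydroxy-6-methylheptan-2-one | C[C@@H](CCCC(C)=O)CO | intermediate
8 | (2S)-2-methyl-6-oxoheptyl N,N-diisopropylcarbamate | C[C@@H](CCCC(C)=O)COC(=O)N(C(C)C)C(C)C | intermediate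
9 | diethyl (6S)-7-(diisopropylcarbamoyloxy)-6-methylhept-1-en-2-yl phosphate | C[C@@H](CCCC(=C)OP(=O)(OCC)OCC)COC(=O)N(C(C)C)C(C)C | intermediate (not isolated)
10 | lithium acetylide of (2S)-2-methylhept-6-yn-1-yl N,N-diisopropylcarbamate | C[C@@H](CCCC#C[Li])COC(=O)N(C(C)C)C(C)C | intermediate (not isolated)
11 | (2S)-2-methyl-7-(trimethylsilyl)hept-6-yn-1-yl N,N-diisopropylcarbamate | C[C@@H](CCCC#C[Si](C)(C)C)COC(=O)N(C(C)C)C(C)C | intermediate
12 | (2E,6E)-farnesol | CC(C)=CCC/C(C)=C/CC/C(C)=C/CO | starting material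
13 | (±)-drimenol (racemate; the mirror image of the SMILES is equally present) | CC1=CC[C@@H]2C(C)(C)CCC[C@@]2(C)[C@@H]1CO | intermediate
14 | ent-drimenol, [(1R,4aR,8aR)-2,5,5,8a-tetramethyl-1,4,4a,5,6,7,8,8a-octahydronaphthalen-1-yl]methanol | CC1=CC[C@@H]2C(C)(C)CCC[C@@]2(C)[C@@H]1CO | intermediate
15 | ent-drimenyl iodide | CC1=CC[C@@H]2C(C)(C)CCC[C@@]2(C)[C@@H]1CI | intermediate
16 | ent-drimenyl pinacol boronate (same ring configuration as 14) | CC1=CC[C@@H]2C(C)(C)CCC[C@@]2(C)[C@@H]1CB1OC(C)(C)C(C)(C)O1 | intermediate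
17 | (1S,2S)-1-lithio-2-methyl-7-(trimethylsilyl)hept-6-yn-1-yl N,N-diisopropylcarbamate | C[C@@H](CCCC#C[Si](C)(C)C)[C@H]([Li])OC(=O)N(C(C)C)C(C)C | intermediate (not isolated)
18 | lithium boronate complex of 17 and 16 | [Li+].C[C@@H](CCCC#C[Si](C)(C)C)[C@@H](OC(=O)N(C(C)C)C(C)C)[B-]1(C[C@@H]2C(C)=CC[C@@H]3C(C)(C)CCC[C@@]23C)OC(C)(C)C(C)(C)O1 | intermediate (not isolated)
19 | secondary pinacol boronic ester at C12 (boron in place of the later hydroxyl) | C[C@@H](CCCC#C[Si](C)(C)C)[C@H](C[C@@H]1C(C)=CC[C@@H]2C(C)(C)CCC[C@@]12C)B1OC(C)(C)C(C)(C)O1 | intermediate (not isolated)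
20 | (2S,3S)-3-methyl-1-[(1R,4aR,8aR)-2,5,5,8a-tetramethyl-1,4,4a,5,6,7,8,8a-octahydronaphthalen-1-yl]-8-(trimethylsilyl)oct-7-yn-2-ol | CC1=CC[C@@H]2C(C)(C)CCC[C@@]2(C)[C@@H]1C[C@H](O)[C@@H](C)CCCC#C[Si](C)(C)C | intermediate (not isolated)
21 | (2S,3S)-3-methyl-1-[(1R,4aR,8aR)-2,5,5,8a-tetramethyl-1,4,4a,5,6,7,8,8a-octahydronaphthalen-1-yl]oct-7-yn-2-ol | CC1=CC[C@@H]2C(C)(C)CCC[C@@]2(C)[C@@H]1C[C@H](O)[C@@H](C)CCCC#C | intermediate
22 | 2,5-dimethoxybenzyl chloride | COc1ccc(OC)c(CCl)c1 | starting material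
23 | (E)-alkenyl(dimethyl)alane of 21, with the hydroxyl as its dimethylaluminium alkoxide | CC1=CC[C@@H]2C(C)(C)CCC[C@@]2(C)[C@@H]1C[C@H](O[Al](C)C)[C@@H](C)CCC/C(C)=C/[Al](C)C | intermediate (not isolated)
24 | (2S,3S,7E)-9-(2,5-dimethoxyphenyl)-3,7-dimethyl-1-[(1R,4aR,8aR)-2,5,5,8a-tetramethyl-1,4,4a,5,6,7,8,8a-octahydronaphthalen-1-yl]non-7-en-2-ol | CC1=CC[C@@H]2C(C)(C)CCC[C@@]2(C)[C@@H]1C[C@H](O)[C@@H](C)CCC/C(C)=C/Cc1cc(OC)ccc1OC | intermediate
25 | pyridinium sulfate of 24 | CC1=CC[C@@H]2C(C)(C)CCC[C@@]2(C)[C@@H]1C[C@H](OS(=O)(=O)[O-])[C@@H](C)CCC/C(C)=C/Cc1cc(OC)ccc1OC.c1cc[nH+]cc1 | intermediate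
26 | pyridinium sulfate of the 2-substituted 1,4-benzoquinone | CC1=CC[C@@H]2C(C)(C)CCC[C@@]2(C)[C@@H]1C[C@H](OS(=O)(=O)[O-])[C@@H](C)CCC/C(C)=C/CC1=CC(=O)C=CC1=O.c1cc[nH+]cc1 | intermediate (not isolated)
27 | (2S,3S,7E)-9-(2,5-dihydroxyphenyl)-3,7-dimethyl-1-[(1R,4aR,8aR)-2,5,5,8a-tetramethyl-1,4,4a,5,6,7,8,8a-octahydronaphthalen-1-yl]non-7-en-2-yl hydrogen sulfate | CC1=CC[C@@H]2C(C)(C)CCC[C@@]2(C)[C@@H]1C[C@H](OS(=O)(=O)O)[C@@H](C)CCC/C(C)=C/Cc1cc(O)ccc1O | target

## Step count and risks

Total steps: 14. Longest linear sequence: 10 (steps 1–6, then 11–14); the decalin branch is steps 7–10.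

**Step 11 (lithiation–borylation).** The carbamate is β-branched and the boronic ester is hindered, so the lithiation or the 1,2-shift may be slow or less selective. Fallback, setting out from 11 and 15 and returning at 20: LiAlH4 cleaves the carbamate of 11 to (2S)-2-methyl-7-(trimethylsilyl)hept-6-yn-1-ol F6, and NaOCl with catalytic TEMPO gives (2S)-2-methyl-7-(trimethylsilyl)hept-6-ynal F7. Iodide 15 is converted by iodine–zinc exchange (Et2Zn, CuI cat.) into bis(ent-drimenyl)zinc F8. F8 adds to F7 under Ti(OiPr)4 and (1R,2R)-1,2-bis(trifluoromethanesulfonamido)cyclohexane catalysis (catalyst-controlled alkyl transfer to the aldehyde), giving silyl alkynol 20, which is desilylated (K2CO3, MeOH) to 21 as before.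

**Step 8 (lipase resolution).** The selectivity factor for drimenol itself may be modest. Fallback, setting out from 13 and returning at 14: esterify 13 with (S)-naproxen (DCC, DMAP) to give ent-drimenyl (S)-naproxenate F4 together with its (1S,4aS,8aS)-drimenyl diastereomer F5. Separate the two by crystallisation or chromatography, then saponify F4 (LiOH, THF/H2O) to 14.

**Step 2 (enantioselective deprotonation).** The ee or the sense of induction may fall short. Fallback, setting out from 2 and returning at 8: an enzymatic Baeyer–Villiger desymmetrisation (cyclohexanone monooxygenase, O2, NADPH recycling) gives (3S,7R)-3,7-dimethyloxepan-2-one F1. LiAlH4 then gives (2S,6R)-2-methylheptane-1,6-diol F2. Selective carbamoylation of the primary hydroxyl (iPr2NCOCl, Et3N) gives (2S,6R)-6-hydroxy-2-methylheptyl N,N-diisopropylcarbamate F3, and NaOCl with catalytic TEMPO oxidises the secondary alcohol to 8.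

## Further compounds

F1 | step 2 | (3S,7R)-3,7-dimethyloxepan-2-one | C[C@H]1CCC[C@@H](C)OC1=O
F2 | step 2 | (2S,6R)-2-methylheptane-1,6-diol | C[C@@H](CCC[C@@H](C)O)CO
F3 | step 2 | (2S,6R)-6-hydroxy-2-methylheptyl N,N-diisopropylcarbamate | C[C@@H](CCC[C@@H](C)O)COC(=O)N(C(C)C)C(C)C
F4 | step 8 | ent-drimenyl (S)-naproxenate | CC1=CC[C@@H]2C(C)(C)CCC[C@@]2(C)[C@@H]1COC(=O)[C@@H](C)c1ccc2cc(OC)ccc2c1
F5 | step 8 | (1S,4aS,8aS)-drimenyl (S)-naproxenate | CC1=CC[C@H]2C(C)(C)CCC[C@]2(C)[C@H]1COC(=O)[C@@H](C)c1ccc2cc(OC)ccc2c1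
F6 | step 11 | (2S)-2-methyl-7-(trimethylsilyl)hept-6-yn-1-ol | C[C@@H](CCCC#C[Si](C)(C)C)CO
F7 | step 11 | (2S)-2-methyl-7-(trimethylsilyl)hept-6-ynal | C[C@@H](CCCC#C[Si](C)(C)C)C=O
F8 | step 11 | bis(ent-drimenyl)zinc | CC1=CC[C@@H]2C(C)(C)CCC[C@@]2(C)[C@@H]1C[Zn]C[C@@H]1C(C)=CC[C@@H]2C(C)(C)CCC[C@@]12C
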